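Look at the reagent first.

substrate 1.0 mM (in portions, 4); reagent in the second phase 1.20 mM; time 80 min; volume of the second phase over the first 2.0; the portions of substrate follow each other after 40 s, the first at the start

    target ⇌ isomer of the product (K1 = 1.7, k1 = 0.048 s⁻¹)
    reagent in the reaction phase ⇌ reagent in the second phase, rate k2*([reagent in the reaction phase] - [reagent in the second phase]/K2) per volume of the first phase (K2 = 0.38, k2 = 0.10 s⁻¹)
    substrate + reagent in the reaction phase → target (k3 = 43 L mol⁻¹ s⁻¹)

- in the second phase: reagent in the second phase; everything else is in the first
- charges count per volume of the first phase; a concentration in a rate is the amount of a species over the volume of its own phase; every rate counts per litre of the first phase
- the reaction counts as stopped when no species that holds the substrate changes by six tenths of a point or more over the second half of the time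
- run time (flask): 80 min

1. which holds at 80 min: what has brought the reaction to rest, or that it has not come to rest (it is still moving / all of the substrate has reacted / forward and back rates have come level)
2. share of the substrate used up at 80 min
3. target at 80 min, in percent of the substrate charged
4. isomer of the product at 80 min, in percent of the substrate charged
5. amount of target if the flask were left three thousand times as long, in percent of the substrate charged

**Is there enough reagent in this flask?** Yes. Charges count per volume of the first phase, so 1.20 mM of reagent in the second phase stands directly against 1.0 mM of substrate. Each coupling takes one of each, and the flask holds more reagent than substrate, so the substrate is the limiting reagent and the excess is 0.200 mM.

**But that excess is split between two phases. Is the end of the coupling not too slow?** At the end of the coupling, the excess divides between the two phases according to the partition ratio and the volume ratio, leaving 0.114 mM as c(reagent in the reaction phase). That gives the last substrate a half-life of 2.36 min, far shorter than the 80 min allowed. So I commit to full conversion.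

**How much of the product is target?** Target and isomer of the product relax towards each other with a half-life of 0.152 min, which is also far shorter than the time. The order in which they formed therefore stops mattering. I keep 37.0% as the target's share: the part of the coupled product that stands as target once the balance holds, one part against 1.7. The rule, for a flask in which the coupling has run to its end and the balance holds, is that target, in percent of the substrate charged, is this share times the smaller charge over the substrate charge. For this flask I get 37.0% target and 63.0% isomer of the product.

The forecast agrees with my reckoning: all of the substrate has reacted, conversion 100%, target 37%, isomer of the product 63%, and 37% target after the very long wait. Its grounds are that “The irreversible coupling then leaves the target and its isomer at their fast equilibrium”.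

In the simulation of this flask, all of the substrate has reacted, with conversion 100%, target 37.0%, isomer of the product 63.0%, and 37.0% target after the very long wait.

In this flask the isomer of the product stops at 63.0% because of the backward run to target: the same run without that step puts it at 100%. The target's 37.0% is thus a balance, not a stage on the way to something else, and waiting ten times as long leaves the isomer of the product where it stands.

The neighbour flask charged with 1.7 mM of substrate has more substrate than reagent, so the rule takes the reagent charge as the smaller one. It gives 26.1% target with 29.4% of the substrate left. The simulated neighbour holds 26.1% target and 29.4% substrate at 80.0 min.

(The constants used here come from no measurement, and the outcome is calculated.)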